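**Assumption (one line):** The target is made exactly as drawn, with a trans ring fusion at C8–C8′ (H-8/H-8′ anti; 7S,8S,8′S,7′R,9′R), and the C9′ lactol anomer is assumed to equilibrate to the drawn one.

**Retrosynthesis**
- The lactol comes from DIBAL reduction of a trans-fused furofuranone, and the phenols are carried as allyl ethers removed by Pd(0) at the end.
- The lactone ring is formed last, by TEMPO/BAIB oxidative lactonisation of a 1,4-diol on an already formed tetrahydrofuran.
- The THF ring is formed first, while it is still unstrained, by Mitsunobu cyclodehydration of the primary alcohol with the benzylic C7′–OH.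
- All four stereocentres (C7, C8, C8′, C7′) are set in one double magnesium-catalysed anti-aldol of a succinyl bis-imide carrying a chiral thiazolidinethione at one end and an (R)-oxazolidinone at the other. The two aldol units are mirror-related, which gives the C8/C8′ relationship of the target. The different imide types let NaBH4 differentiate the ends.
- The bis-imide is assembled from (R)-oxazolidinone, succinic anhydride and the thiazolidinethione.

---

**Step 1**
Reactants: 1 (R)-4-benzyl-1,3-oxazolidin-2-one; 2 succinic anhydride
Product: 3 4-[(4R)-4-benzyl-2-oxo-oxazolidin-3-yl]-4-oxobutanoic acid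
Conditions: n-BuLi, THF, −78 °C; then 2, −78 °C → rt; 1 M HCl
Reagents that add atoms: none
Why: The lithiated oxazolidinone opens the anhydride (N-acylation). No stereocentre is formed, and the (R) auxiliary is carried forward.

**Step 2**
Reactants: 3; 4 4-benzyl-1,3-thiazolidine-2-thione (the enantiomer that gives the 7S,8R aldol)
Product: 5 unsymmetrical succinyl bis-imide
Conditions: EDC·HCl, DMAP, CH2Cl2, 0 °C → rt
Reagents that add atoms: none
Why: Carbodiimide (Steglich-type) N-acylation of the thiazolidinethione N–H. This gives a bis-imide with two chemically different chiral ends.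

**Step 3**
Reactants: 5; 6 4-(allyloxy)-3-methoxybenzaldehyde (2.6 equiv)
Product: 7 bis-anti-aldol adduct
Conditions: MgBr2·OEt2 (0.4 equiv), Et3N, TMSCl, EtOAc, rt; then TFA, MeOH
Reagents that add atoms: none (the TMS ethers are cleaved in the work-up)
Why: This is the magnesium halide-catalysed anti-aldol (Evans) of N-acyl imides, via the chelated Mg enolate. The thiazolidinethione end gives (7S,8R) and the (R)-oxazolidinone end gives (7′R,8′S), both anti and mirror-related. This sets C7, C8, C8′ and C7′ and gives the C8/C8′ arrangement of the target.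

**Step 4**
Reactants: 7
Product: 8 mono-alcohol imide (C9 = CH2OH; C9′ still the oxazolidinone imide)
Conditions: NaBH4, THF/H2O, 0 °C
Reagents that add atoms: none
Why: Reductive cleavage of an N-acyl imide to the primary alcohol. The thiazolidinethione imide is far more electrophilic than the oxazolidinone imide, so only the C9 end is reduced, and auxiliary 4 is recovered. This step breaks the symmetry of the two ends, and no stereocentre is touched.

**Step 5**
Reactants: 8
Product: 9 trans-3,4-disubstituted THF (ring B)
Conditions: PPh3, DIAD, THF, 0 °C → rt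
Reagents that add atoms: none
Why: Mitsunobu cyclodehydration of a 1,4-diol. The unhindered primary alcohol is activated and the C7′–OH closes a 5-exo-tet ring. The carbon attacked is CH2 and the C7′–O bond is never broken, so C7′ is retained. C7–OH can only form an oxetane, which is disfavoured.

**Step 6**
Reactants: 9
Product: 10 diol (C9′ = CH2OH)
Conditions: LiBH4, MeOH, Et2O, 0 °C
Reagents that add atoms: none
Why: Reductive removal of the oxazolidinone to the primary alcohol; auxiliary 1 is recovered. The ether, the allyl ethers and the benzylic alcohol survive. No stereocentre is affected.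

**Step 7**
Reactants: 10
Product: 11 trans-fused furofuranone (ring A)
Conditions: TEMPO (10 mol %), PhI(OAc)2 (2.2 equiv), CH2Cl2, rt
Reagents that add atoms: none
Why: TEMPO/BAIB oxidative lactonisation of a 1,4-diol: the primary alcohol goes to the aldehyde, the C7–OH traps it as the lactol, and the lactol is oxidised to the γ-lactone. Irreversible oxidation of the lactol pulls the strained trans-fused ring closed. The benzylic stereocentres are untouched.

**Step 8**
Reactants: 11
Product: 12 bis-O-allyl lactol
Conditions: DIBAL-H (1.2 equiv), CH2Cl2, −78 °C; then Rochelle salt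
Reagents that add atoms: none
Why: Partial reduction of a lactone to the lactol, which is held at −78 °C as the aluminium hemiacetal. The new C9′ centre is an equilibrating anomeric centre, and the drawn anomer is assumed to predominate. No other stereocentre is affected.

**Step 9**
Reactants: 12
Product: 13 target
Conditions: Pd(PPh3)4 (5 mol %), PhSiH3, CH2Cl2, rt
Reagents that add atoms: none
Why: Tsuji–Trost-type Pd(0) deallylation of the aryl allyl ethers with a hydride allyl scavenger. This is neutral, so the strained lactol is not ring-opened or epimerised, and the benzylic C–O bonds are not hydrogenolysed.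

---

**Compound list**

| No. | Name | SMILES | Role |
|---|---|---|---|
| 1 | (R)-4-benzyl-1,3-oxazolidin-2-one | `O=C1N[C@H](Cc2ccccc2)CO1` | starting material |
| 2 | succinic anhydride | `O=C1CCC(=O)O1` | starting material |
| 3 | 4-[(4R)-4-benzyl-2-oxo-oxazolidin-3-yl]-4-oxobutanoic acid | `OC(=O)CCC(=O)N1[C@H](Cc2ccccc2)COC1=O` | intermediate |
| 4 | 4-benzyl-1,3-thiazolidine-2-thione (one enantiomer, drawn without stereodescriptors throughout) | `S=C1NC(Cc2ccccc2)CS1` | starting material |
| 5 | unsymmetrical succinyl bis-imide (thiazolidinethione / (R)-oxazolidinone) | `O=C(CCC(=O)N1C(Cc2ccccc2)CSC1=S)N1[C@H](Cc2ccccc2)COC1=O` | intermediate |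
| 6 | 4-(allyloxy)-3-methoxybenzaldehyde | `C=CCOc1ccc(C=O)cc1OC` | starting material |
| 7 | bis-anti-aldol adduct (lignan C7S,C8R on the thiazolidinethione half; C7′R,C8′S on the oxazolidinone half) | `S=C1SCC(Cc2ccccc2)N1C(=O)[C@@H]([C@H](O)c1ccc(OCC=C)c(OC)c1)[C@@H]([C@@H](O)c1ccc(OCC=C)c(OC)c1)C(=O)N1[C@H](Cc2ccccc2)COC1=O` | intermediate |
| 8 | C9-alcohol, C9′-oxazolidinone imide (7S,8S,8′S,7′R) | `OC[C@@H]([C@H](O)c1ccc(OCC=C)c(OC)c1)[C@@H]([C@@H](O)c1ccc(OCC=C)c(OC)c1)C(=O)N1[C@H](Cc2ccccc2)COC1=O` | intermediate |
| 9 | trans-3,4-disubstituted 2-aryl-THF imide (7S,8S,8′S,7′R) | `C1O[C@@H](c2ccc(OCC=C)c(OC)c2)[C@@H](C(=O)N2[C@H](Cc3ccccc3)COC2=O)[C@@H]1[C@H](O)c1ccc(OCC=C)c(OC)c1` | intermediate |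
| 10 | THF diol, C9′ = CH2OH (7S,8S,8′R,7′R) | `C1O[C@@H](c2ccc(OCC=C)c(OC)c2)[C@@H](CO)[C@@H]1[C@H](O)c1ccc(OCC=C)c(OC)c1` | intermediate |
| 11 | bis-O-allyl trans-fused furofuranone (7S,8S,8′S,7′R) | `COc1cc([C@H]2OC(=O)[C@H]3[C@H]2CO[C@H]3c2ccc(OCC=C)c(OC)c2)ccc1OCC=C` | intermediate |
| 12 | bis-O-allyl lactol (7S,8S,8′S,7′R,9′R) | `COc1cc([C@H]2O[C@@H](O)[C@H]3[C@H]2CO[C@H]3c2ccc(OCC=C)c(OC)c2)ccc1OCC=C` | intermediate |
| 13 | target | `COc1cc([C@H]2O[C@@H](O)[C@H]3[C@H]2CO[C@H]3c2ccc(O)c(OC)c2)ccc1O` | target |

**Total step count:** 9
**Longest linear sequence:** 9 steps (1 → 3 → 5 → 7 → 8 → 9 → 10 → 11 → 12 → 13)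

**Three steps most likely to fail**
1. **Step 3, double anti-aldol.** It may stop at the mono-aldol, the oxazolidinone's Mg-anti facial sense may be opposite to that assumed, or the hindered second enolisation may be slow. Fallback: run a double Evans syn-aldol (Bu2BOTf, Et3N) on the bis-imide with (R)-thiazolidinethione and (S)-oxazolidinone ends. Then invert both benzylic carbinols by Mitsunobu with p-nitrobenzoic acid, followed by K2CO3/MeOH, before Step 4.
2. **Step 5, Mitsunobu THF closure.** The benzylic alcohols may ionise or eliminate, or C7–OH may acylate onto the imide. Fallback: reduce the thiazolidinethione end of 7 with DIBAL at −78 °C to the aldehyde, which lactolises with C7′–OH, then reduce the lactol to the THF ether with Et3SiH/BF3·OEt2 (ionic hydrogenation). This replaces the alcohol-activation approach with an oxocarbenium reduction.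
3. **Step 7, strained trans-fused lactonisation.** The trans ring fusion costs about 6 kcal/mol. The lactol may stay ring-opened, benzylic C7–OH may be oxidised, or C8′ may epimerise toward the cis-fused lactone. Fallback: skip the oxidation level change and treat imide 9 directly with DIBAL at −78 °C to give the aldehyde, which lactolises with C7–OH to give 12 in one step.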